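C12 and C13 are joined by a decarboxylative radical conjugate addition onto a temporary δ-lactone. The route has 26 steps, with a longest linear sequence of 13.

**Retrosynthetic overview**

1. Locants: polyol chain C1 (=CH2) to C15 (methyl on C14); acid chain C1′–C12′. End game: target 38 ⇐ terminal enyne 37 (semihydrogenation) ⇐ silyl ethers 36 ⇐ 12‑carboxymethyl acid 35 (photodecarboxylation leaves the 12‑methyl) ⇐ saturated δ‑lactone 34.
2. Central cut C12–C13: acid 13 is decarboxylated to the primary C13 radical. C13–C15 are bought as methyl (R)‑3‑hydroxybutanoate, and 13 already carries the complete acyl chain. The radical adds to C12 of unsaturated δ‑lactone 32, which carries the whole C1–C12 half.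
3. Enabling feature: C12 and C13 are each β to oxygen (O–C11 and O–C14). This is a 1,4‑dioxygen pair of like polarity, and an anion on either carbon would eliminate. O–C10 lies 1,5 to the carbon of the 12‑methyl group, so that methyl is carried as CH2–C(=O)–O–C10 in a temporary six‑membered ring (O, C10, C11, C12, CH2, C=O). The ring activates C12 and shields one face with the cis 11‑OTBS and C9‑acyl groups.
4. 32 ⇐ ring‑closing metathesis of acrylate 31 ⇐ boron aldol C7–C8 of aldehyde 21 (C1–C7; C5 by catalytic ketone allylboration) with methyl ketone 28 (C8–C12; C10 and C11 from L‑tartrate). 13 ⇐ cross metathesis C6′=C7′ of vinyl oxirane 5 with dienoate 8.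
5. Ring order: oxirane (step 2), then the temporary δ‑lactone (closed in step 21, opened in step 23). The bought dioxolane of 22 is removed in step 16.

Key step: step 22

Remark on the chemistry: 38 is drawn and handled as the open‑chain 9‑ketone. A C5‑OH/C9 hemiketal form, if populated, is the same compound in equilibrium.

**Acid half (C13–C15 and C1′–C12′)**

Step 1
Reactants: 1 3‑methylbutanal; 2 (triphenylphosphoranylidene)acetaldehyde
Product: 3 (E)‑5‑methylhex‑2‑enal
Conditions: toluene, 80 °C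
Reagents that add atoms: none
Why: Wittig olefination with a formyl‑stabilised ylide, which should give the E‑enal.

Step 2
Reactants: 3 (E)‑5‑methylhex‑2‑enal
Product: 4 (2S,3R)‑3‑(2‑methylpropyl)oxirane‑2‑carbaldehyde
Conditions: 35% aq H2O2, (S)‑2‑{bis[3,5‑bis(trifluoromethyl)phenyl](trimethylsilyloxy)methyl}pyrrolidine (10 mol %), CH2Cl2, rt
Reagents that add atoms: hydrogen peroxide, OO
Why: Iminium/enamine organocatalytic epoxidation of an enal, in which the bulky group of the S catalyst blocks one face of the E‑iminium ion so that both oxirane centres (C8′, C9′) should be set trans in one event.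

Step 3
Reactants: 4 epoxy aldehyde
Product: 5 (2R,3R)‑2‑(2‑methylpropyl)‑3‑vinyloxirane
Conditions: MePPh3Br, KN(SiMe3)2, THF, −78 → 0 °C
Reagents that add atoms: methyltriphenylphosphonium bromide, C[P+](c1ccccc1)(c1ccccc1)c1ccccc1.[Br-]
Why: Wittig methylenation at low temperature, which leaves the oxirane centres untouched.

Step 4
Reactants: 6 pent‑4‑enal; 7 ethyl 2‑(triphenylphosphoranylidene)propanoate
Product: 8 ethyl (E)‑2‑methylhepta‑2,6‑dienoate
Conditions: CH2Cl2, rt
Reagents that add atoms: none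
Why: Wittig olefination with an ester‑stabilised, α‑branched ylide, which should give the E‑trisubstituted enoate (C2′=C3′).

Step 5
Reactants: 8 dienoate; 5 vinyl oxirane (excess)
Product: 9 ethyl (2E,6E)‑2‑methyl‑7‑[(2R,3R)‑3‑(2‑methylpropyl)oxiran‑2‑yl]hepta‑2,6‑dienoate
Conditions: second‑generation Hoveyda–Grubbs catalyst (5 mol %), CH2Cl2, 40 °C
Reagents that add atoms: none
Why: Olefin cross metathesis of two monosubstituted alkenes, in which the trisubstituted conjugated C2′=C3′ bond is inert and the E‑alkene C6′=C7′ should prevail as the thermodynamic product.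

Step 6
Reactants: 9 ethyl ester
Product: 10 (2E,6E)‑2‑methyl‑7‑[(2R,3R)‑3‑(2‑methylpropyl)oxiran‑2‑yl]hepta‑2,6‑dienoic acid
Conditions: LiOH, THF/MeOH/H2O, rt; then cold dilute HCl to pH 4
Reagents that add atoms: lithium hydroxide, [Li+].[OH-]
Why: Ester saponification, to which the vinyl oxirane is stable.

Step 7
Reactants: 10 acid; 11 methyl (R)‑3‑hydroxybutanoate
Product: 12 methyl (3R)‑3‑(acyloxy)butanoate (acyl = that of 10)
Conditions: DIC, DMAP (cat.), CH2Cl2, 0 °C → rt
Reagents that add atoms: none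
Why: Steglich esterification at oxygen, so the bought C14 centre is retained.

Step 8
Reactants: 12 diester
Product: 13 (3R)‑3‑(acyloxy)butanoic acid (acyl = that of 10)
Conditions: Me3SnOH, 1,2‑dichloroethane, 70 °C; then cold 0.1 M HCl wash
Reagents that add atoms: trimethyltin hydroxide, C[Sn](C)(C)O
Why: Neutral tin‑hydroxide ester cleavage, which takes the unhindered methyl ester, spares the hindered conjugated secondary ester, and avoids β‑elimination of the acyloxy group.

**Aldehyde C1–C7**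

Step 9
Reactants: 14 pentane‑2,4‑dione
Product: 15 (E)‑4‑oxopent‑2‑en‑2‑yl trifluoromethanesulfonate
Conditions: Tf2O, aq Me4NOH, hexanes, 0 °C
Reagents that add atoms: trifluoromethanesulfonic anhydride, O=S(=O)(OS(=O)(=O)C(F)(F)F)C(F)(F)F
Why: Biphasic O‑triflation of a 1,3‑dicarbonyl enolate, in which the non‑coordinating cation favours the extended enolate and hence the E‑enol triflate.

Step 10
Reactants: 15 enol triflate; 16 ethynyltrimethylsilane
Product: 17 (E)‑4‑methyl‑6‑(trimethylsilyl)hex‑3‑en‑5‑yn‑2‑one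
Conditions: PdCl2(PPh3)2 (2 mol %), CuI (4 mol %), Et3N, THF, 0 °C → rt
Reagents that add atoms: none
Why: Sonogashira coupling with retention of alkene geometry, which fixes C3=C4 (E) and carries the future C1=C2 vinyl group as a silyl‑capped alkyne that is inert to radicals.

Step 11
Reactants: 17 enynone; 18 diisopropyl allylboronate
Product: 19 (4S,5E)‑4,6‑dimethyl‑8‑(trimethylsilyl)octa‑1,5‑dien‑7‑yn‑4‑ol
Conditions: (S)‑3,3′‑dibromo‑1,1′‑bi‑2‑naphthol (15 mol %), toluene/PhCF3, −35 °C
Reagents that add atoms: none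
Why: Chiral‑diol‑catalysed allylboration of a methyl ketone through a closed chair with the alkenyl group equatorial, in which the S diol is assigned by analogy with aryl and alkenyl methyl ketones to give the (5S) carbinol and the cyclic transition state enforces 1,2‑addition.

Step 12
Reactants: 19 tertiary alcohol
Product: 20 triethylsilyl ether of 19
Conditions: TESOTf, 2,6‑lutidine, CH2Cl2, 0 °C
Reagents that add atoms: triethylsilyl trifluoromethanesulfonate, CC[Si](CC)(CC)OS(=O)(=O)C(F)(F)F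
Why: Silyl triflate silylation, which is strong enough for a tertiary alcohol.

Step 13
Reactants: 20 silyl ether
Product: 21 (3S,4E)‑3,5‑dimethyl‑3‑(triethylsilyloxy)‑7‑(trimethylsilyl)hept‑4‑en‑6‑ynal
Conditions: OsO4 (2 mol %), NaIO4, 2,6‑lutidine, 1,4‑dioxane/H2O, rt
Reagents that add atoms: sodium periodate, [Na+].[O-]I(=O)(=O)=O
Why: Lemieux–Johnson cleavage, which should take the unhindered terminal alkene and leave the trisubstituted enyne alkene that sits next to a quaternary carbon.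

**Ketone C8–C12 and the C1–C12 lactone**

Step 14
Reactants: 22 dimethyl (4R,5R)‑2,2‑dimethyl‑1,3‑dioxolane‑4,5‑dicarboxylate
Product: 24 (4S,5S)‑2,2‑dimethyl‑4,5‑divinyl‑1,3‑dioxolane, via dialdehyde 23 (not isolated)
Conditions: DIBAL‑H (2.1 equiv), toluene, −78 °C; then Ph3P=CH2 (from MePPh3Br, KN(SiMe3)2), THF, −78 °C → rt
Reagents that add atoms: methyltriphenylphosphonium bromide, C[P+](c1ccccc1)(c1ccccc1)c1ccccc1.[Br-]
Why: Half‑reduction of both esters followed by in situ double Wittig methylenation, which avoids handling the epimerisable dialdehyde and carries C10 and C11 unchanged from L‑tartrate.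

Step 15
Reactants: 24 divinyl dioxolane
Product: 25 1‑[(4R,5S)‑2,2‑dimethyl‑5‑vinyl‑1,3‑dioxolan‑4‑yl]ethan‑1‑one
Conditions: PdCl2 (10 mol %), CuCl, O2 (1 atm), DMF/H2O, rt, stopped at partial conversion
Reagents that add atoms: water, O
Why: Wacker–Tsuji oxidation, in which the two vinyl groups are homotopic (C2 axis) so mono‑oxidation gives one compound, and the acetonide of an allylic diol directs water to the internal carbon to give the methyl ketone C8–C9.

Step 16
Reactants: 25 acetonide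
Product: 26 (3R,4S)‑3,4‑dihydroxyhex‑5‑en‑2‑one
Conditions: AcOH/H2O 4:1, 40 °C
Reagents that add atoms: water, O
Why: Acid hydrolysis of the ketal, done here because no acid‑labile group is present yet.

Step 17
Reactants: 26 diol
Product: 27 (3R,4S)‑4‑(tert‑butyldimethylsilyloxy)‑3‑hydroxyhex‑5‑en‑2‑one
Conditions: TBSCl (1.05 equiv), imidazole, CH2Cl2/DMF, −20 → 0 °C
Reagents that add atoms: tert‑butyldimethylsilyl chloride, CC(C)(C)[Si](C)(C)Cl
Why: Regioselective silylation, in which the allylic 11‑OH should react first because the 10‑OH is deactivated by the adjacent acetyl group (inductive effect and internal hydrogen bond).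

Step 18
Reactants: 27 hydroxy ketone
Product: 28 (3R,4S)‑4‑(tert‑butyldimethylsilyloxy)‑2‑oxohex‑5‑en‑3‑yl acrylate
Conditions: acryloyl chloride, iPr2NEt, CH2Cl2, −78 → −20 °C
Reagents that add atoms: acryloyl chloride, C=CC(=O)Cl
Why: O‑acylation at low temperature, which brings in the future 12‑methyl carbon together with its temporary carboxyl carbon and protects O‑10.

Step 19
Reactants: 28 methyl ketone; 21 aldehyde
Product: 30 C1–C12 aldol adduct with (7R)‑hydroxy group, via boron enolate 29 (not isolated)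
Conditions: (+)‑Ipc2BCl, Et3N, Et2O, 0 °C; then 21, −78 → −20 °C; then H2O2, pH 7 buffer, MeOH, 0 °C
Reagents that add atoms: none
Why: Reagent‑controlled boron aldol reaction of a methyl ketone, in which enolisation occurs at the methyl group away from the acyloxy‑bearing carbon and the isopinocampheyl ligands are chosen to give the (7R) carbinol, syn to O‑5.

Step 20
Reactants: 30 aldol adduct
Product: 31 7‑O‑triethylsilyl ether of 30
Conditions: TESOTf, 2,6‑lutidine, CH2Cl2, −78 °C
Reagents that add atoms: triethylsilyl trifluoromethanesulfonate, CC[Si](CC)(CC)OS(=O)(=O)C(F)(F)F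
Why: Silylation that blocks retro‑aldol cleavage and β‑elimination in the later steps.

Step 21
Reactants: 31 acrylate
Product: 32 unsaturated δ‑lactone (5S,6R)‑5‑(TBSO)‑6‑acyl‑5,6‑dihydro‑2H‑pyran‑2‑one carrying C1–C9
Conditions: second‑generation Grubbs catalyst (5 mol %), CH2Cl2 (high dilution), reflux
Reagents that add atoms: none
Why: Ring‑closing metathesis of the acrylate with the C12 vinyl group, which closes the six‑membered ring with a cis alkene while the trisubstituted enyne alkene and the silyl alkyne are too hindered to take part.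

**Union and end game**

Step 22
Reactants: 13 acid (1.5 equiv); 32 unsaturated δ‑lactone
Product: 34 coupled saturated δ‑lactone (4R,5S,6R) with the C12–C13 bond, via phthalimidoyl ester 33 (not isolated)
Conditions: 13, N‑hydroxyphthalimide, DIC, DMAP (5 mol %), CH2Cl2, rt; then 32, Hantzsch ester (1.5 equiv), Ru(bpy)3(PF6)2 (2 mol %), iPr2NEt·HBF4, blue LEDs, rt
Reagents that add atoms: none
Why: The reduced photocatalyst (formed from excited Ru(bpy)3(PF6)2 and Hantzsch ester) passes one electron to phthalimidoyl ester 33, which loses phthalimide anion and CO2 to give the primary C13 radical; this adds to C12, the β‑carbon of the enoate in 32, and the resulting α‑acyl radical takes a hydrogen atom from the Hantzsch ester. The closest known reaction type is the photoredox decarboxylative Giese addition of N‑(acyloxy)phthalimides to butenolides, cyclic enones and unsaturated lactones. No ring is closed; the temporary lactone only serves as activator and template. The one new stereocentre, C12, is controlled by the ring: the 11‑OTBS group and the cis C9‑acyl chain on C10 lie on the same face of the half‑chair, so the radical should enter anti to both, which places C13 trans to O‑11 and gives the 11,12‑anti relationship (12S in the target), while C14 is untouched because the radical centre is one carbon away. The step needs chemoselection among the unsaturated groups and retention of the β‑acyloxy group: only the lactone alkene is electron‑poor, α‑unsubstituted and cis‑locked, whereas C2′=C3′ is a trisubstituted enoate, C6′=C7′ and C3=C4 are unactivated and hindered, the alkyne is silyl‑capped and the 1,3‑diene is absent until step 26, and a β‑acyloxy radical, unlike the corresponding carbanion or alkyl‑metal, does not eliminate. The ammonium salt replaces free amine so that the base‑labile lactone (acidic H‑10, β‑silyloxy group) is not eliminated.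

Step 23
Reactants: 34 saturated δ‑lactone
Product: 35 10‑hydroxy 12‑(carboxymethyl) acid
Conditions: Me3SnOH, 1,2‑dichloroethane, 60 °C; then cold 0.1 M HCl wash, used at once
Reagents that add atoms: trimethyltin hydroxide, C[Sn](C)(C)O
Why: Neutral tin‑hydroxide cleavage, in which the lactone is an activated α‑keto‑alkyl ester and should open before the hindered conjugated ester at O‑14, without enolisation at C10.

Step 24
Reactants: 35 hydroxy acid
Product: 36 12‑methyl compound (10‑OH free, 5,7‑bis‑OTES, 11‑OTBS, 1‑TMS‑alkyne)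
Conditions: Fe(NO3)3·9H2O (5 mol %), di(2‑picolyl)amine (5 mol %), bis(2,4,6‑triisopropylphenyl) disulfide (5 mol %), Na2CO3, 1,2‑dichloroethane/H2O, 390 nm LEDs, rt
Reagents that add atoms: none
Why: Photochemical decarboxylative protonation, in which ligand‑to‑metal charge transfer in the ferric carboxylate gives the carboxyl radical, loss of CO2 gives the primary radical, and the hindered thiol delivers hydrogen, so the temporary carboxyl carbon is erased, CH2 becomes the 12‑methyl group, and C12 is not involved.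

Step 25
Reactants: 36 silyl ethers
Product: 37 terminal enyne tetraol (1,2‑didehydro target)
Conditions: Bu4NF/AcOH (1:1, excess), THF, 0 °C → rt
Reagents that add atoms: none
Why: Buffered fluoride desilylation, which removes both TES groups, the TBS group and the alkynyl TMS group at once without acid (oxirane, tertiary allylic alcohol) or strong base (hydroxy ketones).

Step 26
Reactants: 37 enyne
Product: 38 target
Conditions: H2 (1 atm), Pd on CaCO3 poisoned with Pb(OAc)2 (Lindlar catalyst), quinoline, EtOAc, 0 °C, stopped after one equivalent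
Reagents that add atoms: none
Why: Lindlar semihydrogenation, in which the terminal alkyne is adsorbed and reduced well before di‑ and trisubstituted alkenes, unveiling the C1=C2 vinyl group of the E‑diene.

**Compound list**

1 | 3‑methylbutanal | CC(C)CC=O | starting material
2 | (triphenylphosphoranylidene)acetaldehyde | O=CC=P(c1ccccc1)(c1ccccc1)c1ccccc1 | starting material
3 | (E)‑5‑methylhex‑2‑enal | CC(C)C/C=C/C=O | intermediate
4 | (2S,3R)‑3‑(2‑methylpropyl)oxirane‑2‑carbaldehyde (trans) | O=C[C@H]1O[C@@H]1CC(C)C | intermediate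
5 | (2R,3R)‑2‑(2‑methylpropyl)‑3‑vinyloxirane (trans) | C=C[C@H]1O[C@@H]1CC(C)C | intermediate
6 | pent‑4‑enal | C=CCCC=O | starting material
7 | ethyl 2‑(triphenylphosphoranylidene)propanoate | CCOC(=O)C(C)=P(c1ccccc1)(c1ccccc1)c1ccccc1 | starting material
8 | ethyl (E)‑2‑methylhepta‑2,6‑dienoate | CCOC(=O)/C(C)=C/CCC=C | intermediate
9 | ethyl (2E,6E)‑2‑methyl‑7‑[(2R,3R)‑3‑(2‑methylpropyl)oxiran‑2‑yl]hepta‑2,6‑dienoate | CCOC(=O)/C(C)=C/CC/C=C/[C@H]1O[C@@H]1CC(C)C | intermediate
10 | (2E,6E)‑2‑methyl‑7‑[(2R,3R)‑3‑(2‑methylpropyl)oxiran‑2‑yl]hepta‑2,6‑dienoic acid | OC(=O)/C(C)=C/CC/C=C/[C@H]1O[C@@H]1CC(C)C | intermediate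
11 | methyl (R)‑3‑hydroxybutanoate | COC(=O)C[C@@H](C)O | starting material
12 | methyl (3R)‑3‑(acyloxy)butanoate, acyl of 10 | COC(=O)C[C@@H](C)OC(=O)/C(C)=C/CC/C=C/[C@H]1O[C@@H]1CC(C)C | intermediate
13 | (3R)‑3‑(acyloxy)butanoic acid, acyl of 10 (carboxyl on C13) | OC(=O)C[C@@H](C)OC(=O)/C(C)=C/CC/C=C/[C@H]1O[C@@H]1CC(C)C | intermediate
14 | pentane‑2,4‑dione | CC(=O)CC(C)=O | starting material
15 | (E)‑4‑oxopent‑2‑en‑2‑yl trifluoromethanesulfonate | CC(=O)/C=C(\C)OS(=O)(=O)C(F)(F)F | intermediate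
16 | ethynyltrimethylsilane | C#C[Si](C)(C)C | starting material
17 | (E)‑4‑methyl‑6‑(trimethylsilyl)hex‑3‑en‑5‑yn‑2‑one | CC(=O)/C=C(\C)C#C[Si](C)(C)C | intermediate
18 | diisopropyl allylboronate | C=CCB(OC(C)C)OC(C)C | starting material
19 | (4S,5E)‑4,6‑dimethyl‑8‑(trimethylsilyl)octa‑1,5‑dien‑7‑yn‑4‑ol | C[Si](C)(C)C#C/C(C)=C/[C@@](C)(O)CC=C | intermediate
20 | triethylsilyl ether of 19 | C[Si](C)(C)C#C/C(C)=C/[C@@](C)(O[Si](CC)(CC)CC)CC=C | intermediate
21 | (3S,4E)‑3,5‑dimethyl‑3‑(triethylsilyloxy)‑7‑(trimethylsilyl)hept‑4‑en‑6‑ynal (C1–C7) | C[Si](C)(C)C#C/C(C)=C/[C@@](C)(O[Si](CC)(CC)CC)CC=O | intermediate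
22 | dimethyl (4R,5R)‑2,2‑dimethyl‑1,3‑dioxolane‑4,5‑dicarboxylate (L‑tartrate acetonide) | COC(=O)[C@@H]1OC(C)(C)O[C@H]1C(=O)OC | starting material
23 | (4R,5R)‑2,2‑dimethyl‑1,3‑dioxolane‑4,5‑dicarbaldehyde | O=C[C@@H]1OC(C)(C)O[C@H]1C=O | intermediate
24 | (4S,5S)‑2,2‑dimethyl‑4,5‑divinyl‑1,3‑dioxolane | C=C[C@@H]1OC(C)(C)O[C@H]1C=C | intermediate
25 | 1‑[(4R,5S)‑2,2‑dimethyl‑5‑vinyl‑1,3‑dioxolan‑4‑yl]ethan‑1‑one | CC(=O)[C@@H]1OC(C)(C)O[C@H]1C=C | intermediate
26 | (3R,4S)‑3,4‑dihydroxyhex‑5‑en‑2‑one | CC(=O)[C@H](O)[C@@H](O)C=C | intermediate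
27 | (3R,4S)‑4‑(tert‑butyldimethylsilyloxy)‑3‑hydroxyhex‑5‑en‑2‑one | CC(=O)[C@H](O)[C@@H](O[Si](C)(C)C(C)(C)C)C=C | intermediate
28 | (3R,4S)‑4‑(tert‑butyldimethylsilyloxy)‑2‑oxohex‑5‑en‑3‑yl acrylate (C8–C12) | CC(=O)[C@H](OC(=O)C=C)[C@@H](O[Si](C)(C)C(C)(C)C)C=C | intermediate
29 | enol diisopinocampheylborinate of 28 (C8=C9) | C=C(OB([C@H]1C[C@H]2C[C@@H]([C@@H]1C)C2(C)C)[C@H]1C[C@H]2C[C@@H]([C@@H]1C)C2(C)C)[C@H](OC(=O)C=C)[C@@H](O[Si](C)(C)C(C)(C)C)C=C | intermediate
30 | aldol adduct: 1‑TMS‑1‑yne, 3E, (5S)‑OTES, (7R)‑OH, 9‑one, (10R)‑O‑acryloyl, (11S)‑OTBS, C12 vinyl | C[Si](C)(C)C#C/C(C)=C/[C@@](C)(O[Si](CC)(CC)CC)C[C@@H](O)CC(=O)[C@H](OC(=O)C=C)[C@@H](O[Si](C)(C)C(C)(C)C)C=C | intermediate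
31 | 7‑O‑TES ether of 30 | C[Si](C)(C)C#C/C(C)=C/[C@@](C)(O[Si](CC)(CC)CC)C[C@@H](O[Si](CC)(CC)CC)CC(=O)[C@H](OC(=O)C=C)[C@@H](O[Si](C)(C)C(C)(C)C)C=C | intermediate
32 | (5S,6R)‑5‑(TBSO)‑6‑acyl‑5,6‑dihydro‑2H‑pyran‑2‑one; ring O on C10, ring C5 = C11, ring C4 = C12; cis‑5,6; acyl = C9(=O) with C1–C8 | C[Si](C)(C)C#C/C(C)=C/[C@@](C)(O[Si](CC)(CC)CC)C[C@@H](O[Si](CC)(CC)CC)CC(=O)[C@@H]1OC(=O)C=C[C@@H]1O[Si](C)(C)C(C)(C)C | intermediate
33 | 1,3‑dioxoisoindolin‑2‑yl ester of 13 | O=C(C[C@@H](C)OC(=O)/C(C)=C/CC/C=C/[C@H]1O[C@@H]1CC(C)C)ON1C(=O)c2ccccc2C1=O | intermediate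
34 | (4R,5S,6R)‑tetrahydropyran‑2‑one: C13 chain on ring C4 (= C12) trans to 5‑OTBS and to the 6‑acyl group | C[Si](C)(C)C#C/C(C)=C/[C@@](C)(O[Si](CC)(CC)CC)C[C@@H](O[Si](CC)(CC)CC)CC(=O)[C@@H]1OC(=O)C[C@@H](C[C@@H](C)OC(=O)/C(C)=C/CC/C=C/[C@H]2O[C@@H]2CC(C)C)[C@@H]1O[Si](C)(C)C(C)(C)C | intermediate
35 | open hydroxy acid: 10‑OH, CH2CO2H on C12, other centres as in 34 | C[Si](C)(C)C#C/C(C)=C/[C@@](C)(O[Si](CC)(CC)CC)C[C@@H](O[Si](CC)(CC)CC)CC(=O)[C@H](O)[C@@H](O[Si](C)(C)C(C)(C)C)[C@@H](CC(=O)O)C[C@@H](C)OC(=O)/C(C)=C/CC/C=C/[C@H]1O[C@@H]1CC(C)C | intermediate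
36 | 12‑methyl compound, silyl groups as in 35 | C[Si](C)(C)C#C/C(C)=C/[C@@](C)(O[Si](CC)(CC)CC)C[C@@H](O[Si](CC)(CC)CC)CC(=O)[C@H](O)[C@@H](O[Si](C)(C)C(C)(C)C)[C@@H](C)C[C@@H](C)OC(=O)/C(C)=C/CC/C=C/[C@H]1O[C@@H]1CC(C)C | intermediate
37 | terminal enyne tetraol (target with C1≡C2) | C#C/C(C)=C/[C@@](C)(O)C[C@@H](O)CC(=O)[C@H](O)[C@@H](O)[C@@H](C)C[C@@H](C)OC(=O)/C(C)=C/CC/C=C/[C@H]1O[C@@H]1CC(C)C | intermediate
38 | target (5S,7R,10R,11S,12S,14R,8′R,9′R; 3E,2′E,6′E) | C=C/C(C)=C/[C@@](C)(O)C[C@@H](O)CC(=O)[C@H](O)[C@@H](O)[C@@H](C)C[C@@H](C)OC(=O)/C(C)=C/CC/C=C/[C@H]1O[C@@H]1CC(C)C | target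

**Step count**

- Total steps: 26.
- Longest linear sequence: 13 (steps 9–13 or steps 14–18, then steps 19–26).

**Steps most likely to fail**

**Step 22.** An unstabilised primary radical may add too slowly to a β‑carbon that sits next to the silyloxy‑bearing C11. Premature hydrogen abstraction, or attack on other alkenes, could then take over.

- The fallback sets out from 32 and builds the same bond by polar chemistry, with the ester made afterwards.
- Copper‑mediated conjugate allylation (allylmagnesium bromide, CuBr·SMe2, TMSCl, THF, −78 °C) should enter anti to the 11‑OTBS group and give the 12‑allyl lactone F1.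
- Wacker–Tsuji oxidation (PdCl2, CuCl, O2) gives the 14‑ketone F2.
- Oxazaborolidine‑catalysed borane reduction with the (S)‑methyl catalyst takes the less hindered methyl ketone and gives the (14R)‑alcohol F3.
- Steglich esterification of F3 with acid 10 returns to the route at 34.

**Step 24.** The free 10‑hydroxy ketone may bind iron and be cleaved, or the δ‑hydroxy acid may close back to the lactone before it is decarboxylated.

- The fallback sets out from 35 and goes through a capped, pre‑activated acid.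
- TESOTf/2,6‑lutidine gives the 10‑O‑TES silyl ester F4.
- Mild aqueous methanolysis of the silyl ester gives the 10‑O‑TES acid F5.
- N‑hydroxyphthalimide/DIC gives the phthalimidoyl ester F6.
- Reductive photodecarboxylation (Ru(bpy)3(PF6)2, Hantzsch ester, tert‑butyl thiol, blue LEDs) gives the 10‑O‑TES 12‑methyl compound F7.
- The conditions of step 25 then return to the route at 37.

**Step 5.** Poor E/Z control at C6′=C7′ and self‑metathesis of either partner could erode the cross metathesis.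

- The fallback sets out from 4 (and 7) and forms the alkene by olefination.
- Tetrahydrofuran‑2‑ol and 7 give ethyl (E)‑6‑hydroxy‑2‑methylhex‑2‑enoate F8.
- A Mitsunobu reaction with 1‑phenyl‑1H‑tetrazole‑5‑thiol gives the sulfide F9.
- Molybdate‑catalysed H2O2 oxidation gives the sulfone F10.
- Julia–Kocienski olefination of 4 with F10 (KN(SiMe3)2, DME, −60 °C) should give the E‑alkene and returns to the route at 9. Step 3 is then not needed.

**Further compounds**

F1 | step 22 | 12‑allyl lactone | C[Si](C)(C)C#C/C(C)=C/[C@@](C)(O[Si](CC)(CC)CC)C[C@@H](O[Si](CC)(CC)CC)CC(=O)[C@@H]1OC(=O)C[C@@H](CC=C)[C@@H]1O[Si](C)(C)C(C)(C)C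
F2 | step 22 | 14‑ketone | C[Si](C)(C)C#C/C(C)=C/[C@@](C)(O[Si](CC)(CC)CC)C[C@@H](O[Si](CC)(CC)CC)CC(=O)[C@@H]1OC(=O)C[C@@H](CC(C)=O)[C@@H]1O[Si](C)(C)C(C)(C)C
F3 | step 22 | (14R)‑alcohol | C[Si](C)(C)C#C/C(C)=C/[C@@](C)(O[Si](CC)(CC)CC)C[C@@H](O[Si](CC)(CC)CC)CC(=O)[C@@H]1OC(=O)C[C@@H](C[C@@H](C)O)[C@@H]1O[Si](C)(C)C(C)(C)C
F4 | step 24 | 10‑O‑TES silyl ester | C[Si](C)(C)C#C/C(C)=C/[C@@](C)(O[Si](CC)(CC)CC)C[C@@H](O[Si](CC)(CC)CC)CC(=O)[C@H](O[Si](CC)(CC)CC)[C@@H](O[Si](C)(C)C(C)(C)C)[C@@H](CC(=O)O[Si](CC)(CC)CC)C[C@@H](C)OC(=O)/C(C)=C/CC/C=C/[C@H]1O[C@@H]1CC(C)C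
F5 | step 24 | 10‑O‑TES acid | C[Si](C)(C)C#C/C(C)=C/[C@@](C)(O[Si](CC)(CC)CC)C[C@@H](O[Si](CC)(CC)CC)CC(=O)[C@H](O[Si](CC)(CC)CC)[C@@H](O[Si](C)(C)C(C)(C)C)[C@@H](CC(=O)O)C[C@@H](C)OC(=O)/C(C)=C/CC/C=C/[C@H]1O[C@@H]1CC(C)C
F6 | step 24 | phthalimidoyl ester | C[Si](C)(C)C#C/C(C)=C/[C@@](C)(O[Si](CC)(CC)CC)C[C@@H](O[Si](CC)(CC)CC)CC(=O)[C@H](O[Si](CC)(CC)CC)[C@@H](O[Si](C)(C)C(C)(C)C)[C@@H](CC(=O)ON2C(=O)c3ccccc3C2=O)C[C@@H](C)OC(=O)/C(C)=C/CC/C=C/[C@H]1O[C@@H]1CC(C)C
F7 | step 24 | 10‑O‑TES 12‑methyl compound | C[Si](C)(C)C#C/C(C)=C/[C@@](C)(O[Si](CC)(CC)CC)C[C@@H](O[Si](CC)(CC)CC)CC(=O)[C@H](O[Si](CC)(CC)CC)[C@@H](O[Si](C)(C)C(C)(C)C)[C@@H](C)C[C@@H](C)OC(=O)/C(C)=C/CC/C=C/[C@H]1O[C@@H]1CC(C)C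
F8 | step 5 | ethyl (E)‑6‑hydroxy‑2‑methylhex‑2‑enoate | CCOC(=O)/C(C)=C/CCCO
F9 | step 5 | sulfide | CCOC(=O)/C(C)=C/CCCSc1nnnn1-c1ccccc1
F10 | step 5 | sulfone | CCOC(=O)/C(C)=C/CCCS(=O)(=O)c1nnnn1-c1ccccc1
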